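A direct plan would first make the unprenylated dihydrochalcone davidigenin A1 by BF3·OEt2-promoted Friedel–Crafts acylation of the resorcinol ring.
It would then pass both prenyl groups through O4': Pd(PPh3)4-catalysed O-(1,1-dimethylallyl)ation to the tertiary allyl ether A2, aromatic Claisen shift to 3'-prenyldavidigenin A3, a second etherification to the ether A4 and a second shift to the target.
Its weakest operations would be:
- the O-(1,1-dimethylallyl)ation of an unprotected triphenol, needed twice: only a small acidity gap would single out O4', so the ring B phenol (whose ether would later shift a prenyl group onto ring B), the chelated 2'-OH and direct C-allylation would compete, the second time at an oxygen crowded by the new 3'-prenyl group;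
- the two [3,3] shifts at 120 °C with Pd(PPh3)4 still present: the first would be left to choose between C3' and C5', and the tertiary allyl ethers could be re-ionised, lose isoprene or close onto a neighbouring hydroxyl group to give chromans;
- the chaining of all four events in one flask on the finished core: nothing could be purified or corrected between stages, and every loss would fall on the most advanced material.

**Plan of the new route**
Ring A is cut across C1'–C2' and C5'–C6'. Its carbons C2'(O)–C3'(prenyl)–C4'(O)–C5'(prenyl) alternate exactly as the ester carbon, α-carbon, ketone carbon and γ-carbon of methyl acetoacetate, so this half is the γ,α-diprenylated keto ester, used as its 1-methoxy-1,3-bis(trimethylsilyloxy)diene.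
The only ring hydrogen, C6'–H, sits beside the acyl-bearing C1', so the other half is a terminal ynone that already holds the C(=O)CH2CH2 chain and ring B.
Ring B is bought; ring A arises last, by a Diels–Alder addition that loses methanol and so arrives directly at the oxidation level of the resorcinol.
Both prenyl groups are placed on sp3 carbons by enolate alkylation before any phenol exists, so there is no O-to-C transfer and no choice between ortho positions or among three hydroxyl groups. The finished core sees only the removal of silyl groups.

Key step: step 6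

Remark on the chemistry (assumption): 7 and 15 are racemic and 17 is a mixture of diastereomers; these centres vanish before the achiral target. The C2=C3 bond of 8 and the ketene-acetal bond of 9 and 10 are written without geometry because both carbons become aromatic; only the (3Z) geometry of 10 matters.

**Step 1**
Reactants: 1 methyl acetoacetate; 2 prenyl bromide (1-bromo-3-methylbut-2-ene)
Product: 5 methyl 7-methyl-3-oxooct-6-enoate, via sodium enolate 3 (not isolated), via acetoacetate dianion 4 (not isolated)
Conditions: NaH (1.1 equiv), THF, 0 °C; n-BuLi (1.05 equiv), 0 °C; 2 (1.0 equiv), 0 °C → rt; aq. NH4Cl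
Reagents that add atoms: none
Why: γ-Alkylation of a β-keto ester dianion: after the sodium enolate 3 is deprotonated again by n-BuLi, the terminal carbanion of dianion 4 is the most basic and most nucleophilic site and displaces bromide from the primary allylic carbon of 2 (SN2), so the prenyl group enters only at the γ-carbon, the future C5'.

**Step 2**
Reactants: 5 methyl 7-methyl-3-oxooct-6-enoate; 2 prenyl bromide
Product: 7 methyl 7-methyl-2-(3-methylbut-2-en-1-yl)-3-oxooct-6-enoate (racemic), via sodium enolate 6 (not isolated)
Conditions: NaH (0.98 equiv), THF–DMF (4:1), 0 °C; 2 (1.05 equiv), 0 °C → rt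
Reagents that add atoms: none
Why: Acetoacetic ester alkylation: the soft sodium enolate 6 attacks the primary allylic bromide 2 at carbon (SN2), a slight deficit of base suppresses a second alkylation, and the new stereocentre (the future C3') is formed racemic, which is of no consequence because it becomes sp2 in step 3.

**Step 3**
Reactants: 7 methyl 7-methyl-2-(3-methylbut-2-en-1-yl)-3-oxooct-6-enoate
Product: 10 (3Z)-1-methoxy-7-methyl-2-(3-methylbut-2-en-1-yl)-1,3-bis(trimethylsilyloxy)octa-1,3,6-triene, via silyl enol ether 8 (not isolated), via lithium dienolate 9 (not isolated)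
Conditions: Me3SiCl (1.5 equiv), Et3N (1.6 equiv), toluene, rt, 48 h; filter under argon, concentrate; LiN(i-Pr)2 (1.15 equiv), THF, −78 °C, 1 h; Me3SiCl (1.3 equiv), −78 → 0 °C; pentane, filter, concentrate; used crude under argon
Reagents that add atoms: chlorotrimethylsilane, C[Si](C)(C)Cl
Why: Two-stage formation of a 1-alkoxy-1,3-bis(silyloxy)diene from a β-keto ester: Et3N/Me3SiCl silylates the enol oxygen of the keto group to give 8, LiN(i-Pr)2 then removes a γ-proton (no α-proton is left) to give the extended dienolate 9, which Me3SiCl traps on the ester oxygen; 1,3-allylic strain against the substituents on C2 places the C4 substituent trans to C2, i.e. (3Z), the geometry that lets the diene reach the s-cis conformation in step 6.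

**Step 4**
Reactants: 11 methyl 3-(4-hydroxyphenyl)propanoate
Product: 12 methyl 3-[4-(tert-butyldimethylsilyloxy)phenyl]propanoate
Conditions: t-BuMe2SiCl (1.2 equiv), imidazole (2.5 equiv), DMF, rt
Reagents that add atoms: tert-butyldimethylsilyl chloride, CC(C)(C)[Si](C)(C)Cl
Why: Imidazole-promoted silylation of a phenol, which masks the acidic ring B hydroxyl group that would otherwise quench the Grignard reagents of step 5 and protonate the ketene acetal in step 6; the ester is untouched.

**Step 5**
Reactants: 12 methyl 3-[4-(tert-butyldimethylsilyloxy)phenyl]propanoate; 13 ethynylmagnesium bromide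
Product: 16 5-[4-(tert-butyldimethylsilyloxy)phenyl]pent-1-yn-3-one, via Weinreb amide 14 (not isolated), via magnesium chelate 15 (not isolated)
Conditions: MeNH(OMe)·HCl (1.5 equiv), i-PrMgCl (3.0 equiv), THF, −20 → −5 °C; then 13 (3 equiv, 0.5 M in THF), −5 °C → rt; inverse quench into aq. NaHSO4, 0 °C
Reagents that add atoms: none
Why: One-flask ester-to-ketone conversion through the Weinreb amide (Weinreb ketone synthesis): ClMgN(OMe)Me, made from the amine salt and i-PrMgCl, aminolyses the ester to 14, and the five-membered magnesium chelate 15 formed with 13 does not collapse until the quench, so only one ethynyl group is added; the cold acidic inverse quench protonates the liberated amine before it can add to the terminal ynone, and the aryl silyl ether survives.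

**Step 6**
Reactants: 10 (3Z)-1-methoxy-7-methyl-2-(3-methylbut-2-en-1-yl)-1,3-bis(trimethylsilyloxy)octa-1,3,6-triene; 16 5-[4-(tert-butyldimethylsilyloxy)phenyl]pent-1-yn-3-one
Product: 19 Gancaonin J, via cycloadduct 17 (not isolated), via tris-silyl ether 18 (not isolated)
Conditions: 10 (1.5 equiv), toluene, 0 °C → rt, 12 h, then 70 °C, 2 h; concentrate; Bu4NF (4 equiv), AcOH (4 equiv), THF, 0 °C → rt
Reagents that add atoms: none
Why: Normal-demand Diels–Alder reaction of an electron-rich 1,1,3-trioxygenated diene with an electron-poor terminal ynone: the bond from diene C4 (future C5') to the ynone β-carbon (C6') leads and the bond from the ketene-acetal carbon C1 (future C2') to the α-carbon (C1') follows, giving the cyclohexa-1,4-diene 17, which loses methanol from the mixed ketal carbon and the doubly allylic C–H to give the aromatic tris-silyl ether 18, after which buffered fluoride removes the three silyl groups (any 17 left collapses to the same phenol). The closest known reaction type is the cycloaddition–aromatisation of 1-alkoxy-1,3-bis(silyloxy)buta-1,3-dienes and 1,1-dialkoxy-3-silyloxybuta-1,3-dienes with acetylenic esters and ketones, which gives resorcinol carboxylates and ketones with the same orientation. Ring A is closed by [4+2] cycloaddition, both new ring bonds (C5'–C6' and C1'–C2') forming in the one event. The two stereocentres of 17 are transient and vanish on aromatisation, so no element of control is needed. The step needs regioselectivity, which the substrate secures twice over, since both donor oxygens of 10 (on C1 and C3) put the largest HOMO coefficient on C4 and the ynone LUMO is largest at its unsubstituted β-carbon, so the acyl group must end ortho to O2' and para to O4'; it also needs the s-cis conformation, which the (3Z) geometry (C4 prenyl group outside) allows, and chemoselectivity over the two isolated electron-rich prenyl alkenes, which are not dienophiles for this diene.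

**Compound list**
1 | methyl acetoacetate | COC(=O)CC(C)=O | starting material
2 | prenyl bromide (1-bromo-3-methylbut-2-ene) | CC(C)=CCBr | starting material
3 | sodium enolate of methyl acetoacetate | [Na+].COC(=O)C=C(C)[O-] | intermediate
4 | sodium lithium dianion of methyl acetoacetate | [Na+].[Li+].C=C([O-])C=C([O-])OC | intermediate
5 | methyl 7-methyl-3-oxooct-6-enoate | COC(=O)CC(=O)CCC=C(C)C | intermediate
6 | sodium enolate of 5 | [Na+].COC(=O)C=C([O-])CCC=C(C)C | intermediate
7 | methyl 7-methyl-2-(3-methylbut-2-en-1-yl)-3-oxooct-6-enoate (racemic) | COC(=O)C(CC=C(C)C)C(=O)CCC=C(C)C | intermediate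
8 | methyl 7-methyl-2-(3-methylbut-2-en-1-yl)-3-(trimethylsilyloxy)octa-2,6-dienoate (C2=C3 geometry not defined) | COC(=O)C(CC=C(C)C)=C(O[Si](C)(C)C)CCC=C(C)C | intermediate
9 | lithium (3Z)-1-methoxy-7-methyl-2-(3-methylbut-2-en-1-yl)-3-(trimethylsilyloxy)octa-1,3,6-trien-1-olate | [Li+].COC([O-])=C(CC=C(C)C)/C(O[Si](C)(C)C)=C/CC=C(C)C | intermediate
10 | (3Z)-1-methoxy-7-methyl-2-(3-methylbut-2-en-1-yl)-1,3-bis(trimethylsilyloxy)octa-1,3,6-triene | COC(O[Si](C)(C)C)=C(CC=C(C)C)/C(O[Si](C)(C)C)=C/CC=C(C)C | intermediate
11 | methyl 3-(4-hydroxyphenyl)propanoate | COC(=O)CCc1ccc(O)cc1 | starting material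
12 | methyl 3-[4-(tert-butyldimethylsilyloxy)phenyl]propanoate | COC(=O)CCc1ccc(O[Si](C)(C)C(C)(C)C)cc1 | intermediate
13 | ethynylmagnesium bromide | C#C[Mg]Br | starting material
14 | 3-[4-(tert-butyldimethylsilyloxy)phenyl]-N-methoxy-N-methylpropanamide (Weinreb amide) | CON(C)C(=O)CCc1ccc(O[Si](C)(C)C(C)(C)C)cc1 | intermediate
15 | bromomagnesium 5-[4-(tert-butyldimethylsilyloxy)phenyl]-3-[methoxy(methyl)amino]pent-1-yn-3-olate (chelate, racemic) | C#CC(O[Mg]Br)(N(C)OC)CCc1ccc(O[Si](C)(C)C(C)(C)C)cc1 | intermediate
16 | 5-[4-(tert-butyldimethylsilyloxy)phenyl]pent-1-yn-3-one | C#CC(=O)CCc1ccc(O[Si](C)(C)C(C)(C)C)cc1 | intermediate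
17 | 3-[4-(tert-butyldimethylsilyloxy)phenyl]-1-[6-methoxy-3,5-bis(3-methylbut-2-en-1-yl)-4,6-bis(trimethylsilyloxy)cyclohexa-1,4-dien-1-yl]propan-1-one (mixture of diastereomers) | COC1(O[Si](C)(C)C)C(CC=C(C)C)=C(O[Si](C)(C)C)C(CC=C(C)C)C=C1C(=O)CCc1ccc(O[Si](C)(C)C(C)(C)C)cc1 | intermediate
18 | 1-[3,5-bis(3-methylbut-2-en-1-yl)-2,4-bis(trimethylsilyloxy)phenyl]-3-[4-(tert-butyldimethylsilyloxy)phenyl]propan-1-one | CC(C)=CCc1cc(C(=O)CCc2ccc(O[Si](C)(C)C(C)(C)C)cc2)c(O[Si](C)(C)C)c(CC=C(C)C)c1O[Si](C)(C)C | intermediate
19 | Gancaonin J, 1-[2,4-dihydroxy-3,5-bis(3-methylbut-2-en-1-yl)phenyl]-3-(4-hydroxyphenyl)propan-1-one (achiral) | CC(C)=CCc1cc(C(=O)CCc2ccc(O)cc2)c(O)c(CC=C(C)C)c1O | target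

**Step count and risks**
Total: 6 steps. Longest linear sequence: 4 steps (1, 2, 3, 6); the ynone arm (steps 4 and 5) joins at step 6.

Steps most likely to fail:

1. Step 6. The diene may be lost by proton or silyl transfer before it cycloadds, the union may stop after the first carbon–carbon bond, the ynone may be consumed in an ene reaction with a prenyl group, or silanol may be expelled in place of methanol, which would leave O2' methylated. The fallback sets out from Weinreb amide 14, isolated for this purpose, and comes back to the route at 19; in it ring A would be taken from a benzene and substituted by three directed ortho-metalations. Commercial 1,3-bis(methoxymethoxy)benzene F1 would be lithiated between its two oxygens (n-BuLi, THF, 0 °C) and alkylated with 2 in the presence of CuBr·SMe2 to give 1,3-bis(methoxymethoxy)-2-(3-methylbut-2-en-1-yl)benzene F2. A second lithiation ortho to an acetal oxygen (n-BuLi, TMEDA) and alkylation with 2 would give 1,3-bis(methoxymethoxy)-2,4-bis(3-methylbut-2-en-1-yl)benzene F3. A third lithiation at the last position ortho to an acetal oxygen and addition to 14 would give 1-[2,4-bis(methoxymethoxy)-3,5-bis(3-methylbut-2-en-1-yl)phenyl]-3-[4-(tert-butyldimethylsilyloxy)phenyl]propan-1-one F4. HCl in MeOH and then Bu4NF would free the three phenols and return 19.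

2. Step 3. O-silylation of the hindered α-branched keto ester may stay incomplete, silicon may go to carbon, or the bis-silyl diene may hydrolyse on handling. The fallback sets out from 5 and comes back to the route at 19; in it the order of events would be changed. The unbranched keto ester 5 would give, by the same two-stage silylation (routine without the α-branch), 1-methoxy-7-methyl-1,3-bis(trimethylsilyloxy)octa-1,3,6-triene F5. Cycloaddition of F5 with 16 and buffered fluoride work-up as in step 6 would give 5'-prenyldavidigenin F6. Since C5' is then occupied, nuclear C-prenylation of the 4'-phenoxide with 2 in aqueous KOH (1 equiv) would be directed on ring A to C3', the one carbon left between O2' and O4', and would return 19 after separation from any O-prenyl ether formed alongside.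

3. Step 5. The amine or magnesium alkoxide set free at the quench may add to the terminal ynone, or aminolysis of the ester may stay incomplete in the one-flask procedure. The fallback sets out from 12 and comes back to the route at 16; in it the oxidation level would be adjusted instead. i-Bu2AlH (CH2Cl2, −78 °C) would reduce 12 to 3-[4-(tert-butyldimethylsilyloxy)phenyl]propanal F7, addition of 13 would give racemic 5-[4-(tert-butyldimethylsilyloxy)phenyl]pent-1-yn-3-ol F8, and oxidation with MnO2 would return 16 with no amine in the flask.

**Further compounds**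
F1 | step 6 | 1,3-bis(methoxymethoxy)benzene | COCOc1cccc(OCOC)c1
F2 | step 6 | 1,3-bis(methoxymethoxy)-2-(3-methylbut-2-en-1-yl)benzene | COCOc1cccc(OCOC)c1CC=C(C)C
F3 | step 6 | 1,3-bis(methoxymethoxy)-2,4-bis(3-methylbut-2-en-1-yl)benzene | COCOc1ccc(CC=C(C)C)c(OCOC)c1CC=C(C)C
F4 | step 6 | 1-[2,4-bis(methoxymethoxy)-3,5-bis(3-methylbut-2-en-1-yl)phenyl]-3-[4-(tert-butyldimethylsilyloxy)phenyl]propan-1-one | COCOc1c(CC=C(C)C)c(OCOC)c(CC=C(C)C)cc1C(=O)CCc1ccc(O[Si](C)(C)C(C)(C)C)cc1
F5 | step 3 | 1-methoxy-7-methyl-1,3-bis(trimethylsilyloxy)octa-1,3,6-triene (double-bond geometry not defined) | COC(O[Si](C)(C)C)=CC(O[Si](C)(C)C)=CCC=C(C)C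
F6 | step 3 | 5'-prenyldavidigenin, 1-[2,4-dihydroxy-5-(3-methylbut-2-en-1-yl)phenyl]-3-(4-hydroxyphenyl)propan-1-one | CC(C)=CCc1cc(C(=O)CCc2ccc(O)cc2)c(O)cc1O
F7 | step 5 | 3-[4-(tert-butyldimethylsilyloxy)phenyl]propanal | O=CCCc1ccc(O[Si](C)(C)C(C)(C)C)cc1
F8 | step 5 | 5-[4-(tert-butyldimethylsilyloxy)phenyl]pent-1-yn-3-ol (racemic) | C#CC(O)CCc1ccc(O[Si](C)(C)C(C)(C)C)cc1
A1 | direct plan | davidigenin, 1-(2,4-dihydroxyphenyl)-3-(4-hydroxyphenyl)propan-1-one | O=C(CCc1ccc(O)cc1)c1ccc(O)cc1O
A2 | direct plan | 1-[2-hydroxy-4-(2-methylbut-3-en-2-yloxy)phenyl]-3-(4-hydroxyphenyl)propan-1-one | C=CC(C)(C)Oc1ccc(C(=O)CCc2ccc(O)cc2)c(O)c1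
A3 | direct plan | 3'-prenyldavidigenin, 1-[2,4-dihydroxy-3-(3-methylbut-2-en-1-yl)phenyl]-3-(4-hydroxyphenyl)propan-1-one | CC(C)=CCc1c(O)ccc(C(=O)CCc2ccc(O)cc2)c1O
A4 | direct plan | 1-[2-hydroxy-4-(2-methylbut-3-en-2-yloxy)-3-(3-methylbut-2-en-1-yl)phenyl]-3-(4-hydroxyphenyl)propan-1-one | C=CC(C)(C)Oc1ccc(C(=O)CCc2ccc(O)cc2)c(O)c1CC=C(C)C
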